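**Late readings.** At the last reading of each earlier run, all with c_substrate at 20 mM, target seems to follow the product of the charges, c_reagent × c_free catalyst. Divide the last reading of target, as a fraction of the substrate charged, by that product, and zeta gives 0.00674 mM⁻², gamma 0.00642 mM⁻² and theta 0.00554 mM⁻². With a scatter of 1 percentage point on each reading, I treat these as nearly constant and freeze them at their mean, 0.00623 mM⁻². Call this ratio of late target to c_reagent × c_free catalyst, at that charge of substrate, the reach.

the same everywhere: substrate 20 mM

| run | reagent | free catalyst | remark | time |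
|---|---|---|---|---|
| zeta | 8.9 mM | 1 mM | run made earlier |  |
| gamma | 19 mM | 1 mM | run made earlier |  |
| theta | 22 mM | 1.6 mM | run made earlier |  |
| amber | 22.0 mM | 1.0 mM |  | 80 min |
| grey | 15.0 mM | 4.0 mM |  | 80 min |

| run | time / min | target / % | substrate / % |
|---|---|---|---|
| zeta | 15.0 | 0.5 | 55.0 |
| zeta | 30.0 | 3.1 | 32.5 |
| zeta | 40.0 | 4.8 | 20.9 |
| zeta | 60.0 | 6.0 | 11.1 |
| gamma | 15.0 | 3.0 | 56.7 |
| gamma | 30.0 | 4.2 | 30.8 |
| gamma | 40.0 | 8.6 | 21.6 |
| gamma | 60.0 | 12.2 | 10.7 |
| theta | 15.0 | 5.3 | 42.1 |
| theta | 30.0 | 14.3 | 16.1 |
| theta | 40.0 | 13.9 | 8.3 |
| theta | 60.0 | 19.5 | 3.4 |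

(standard deviation of a reading: 1 percentage point)

- the flask that ends with the higher amount of target, in percent of the substrate charged, or "neither" when 2 percentage points or less lies between them (amber / grey / neither)
- final target, as a percentage of the substrate charged, in amber
- final target, as a percentage of the substrate charged, in grey



**Turned round.** Grey's product exceeds amber's by a factor of 2.73. For amber to draw level, grey's reach would have to sit below amber's by that factor, or a little less for the margin. From zeta to theta, the product grew 3.96-fold, yet the reach as read from those scattered readings fell by a factor of 1.22. So I commit to grey. Carrying the reach unchanged to 80 min, a rough step, I put amber near 13.7% and grey somewhat under 37.4%.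

**The forecast.** The forecast differs from this: it gave 21.5% for amber, 20.5% for grey and so neither, saying “Grey makes intermediate fast but has less reagent”.

**The result.** Amber ends at 16.1% and grey at 28.3%, so the answer is grey.

    substrate + free catalyst → free catalyst + open intermediate (k = 41.7 M⁻¹ min⁻¹)
    free catalyst + open intermediate ⇌ catalyst intermediate (K = 17.0 M⁻¹, k = 48.8 M⁻¹ min⁻¹)
    reagent + catalyst intermediate → free catalyst + target (k = 35.4 M⁻¹ min⁻¹)
    open intermediate → side product (k = 0.0130 min⁻¹)
    target + free catalyst ⇌ isomer of the product + free catalyst, rate k5*[free catalyst]*[target] forward; the back reaction follows from the equilibrium constant (K = 0.760, k = 35.0 M⁻¹ min⁻¹)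

**Why grey.** The charge of free catalyst is the main reason for the gap: grey with amber's charge of it ends at 12.1% instead of 28.3%. At 80 min the reach came out at 0.00731 mM⁻² in amber and 0.00472 mM⁻² in grey, a fall from amber to grey by a factor of 1.55, less than the 2.73 a tie asks for. For the neighbour, grey with 2.4 mM of free catalyst, my mean reach gives 22.4%, and that flask ends at 22.2%.

The readings were generated by integration with made-up constants, and the scatter is random.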